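**Assumptions**
- The biogenesis is taken as a [4+2] union of toluquinone with the 1,3-diene terminus of a β-springene-type diterpene followed by dehydrogenation; the side chain is taken to arise by 10,11-epoxidation, anti opening by water and O-acetylation.
- Acyclic intermediates carry β-springene numbering (C1–C16). (E)-β-Farnesene, prenylmagnesium chloride (0.5 M in THF) and toluquinone are bought.

**Retrosynthetic overview**
1. Target ⇒ toluquinone 9 + acyclic diene 8: Diels–Alder reaction on the 2-substituted butadiene terminus, then loss of four hydrogens, run last on the complete unprotected chain.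
2. 8 ⇒ (10R,11R)-epoxide 6: anti opening by water at C11 (inversion), then acetylation of the C10 hydroxyl.
3. 6 ⇒ C15 epoxy alcohol 3 + prenyl unit 4 (C12–C13 bond, through the primary triflate).
4. 3 ⇒ allylic alcohol 2 (asymmetric epoxidation sets both stereocentres) ⇒ (E)-β-farnesene 1 (oxidation of the terminal E-methyl).
5. Ring order: only one ring is made, the benzo ring, in the final step; the quinone ring comes intact from 9.

**Route**

Step 1
Reactants: 1 (E)-β-farnesene [(6E)-7,11-dimethyl-3-methylidenedodeca-1,6,10-triene]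
Product: 2 (2E,6E)-2,6-dimethyl-10-methylidenedodeca-2,6,11-trien-1-ol
Conditions: SeO2 (0.3 equiv), salicylic acid (0.1 equiv), t-BuOOH (3 equiv), CH2Cl2, rt, 30 h; unreacted 1 recovered
Reagents that add atoms: tert-butyl hydroperoxide, CC(C)(C)OO
Why: Sharpless–Umbreit SeO2/t-BuOOH allylic oxidation (ene reaction, then [2,3]-sigmatropic shift) takes the (E)-methyl of the terminal trisubstituted alkene, as in the known β-farnesene to β-sinensal oxidation, and the [2,3] shift fixes the 2E geometry; no stereocentre is formed.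

Step 2
Reactants: 2 (2E,6E)-2,6-dimethyl-10-methylidenedodeca-2,6,11-trien-1-ol
Product: 3 (2R,3R,6E)-2,3-epoxy-2,6-dimethyl-10-methylidenedodeca-6,11-dien-1-ol
Conditions: Ti(OiPr)4 (10 mol%), D-(−)-diethyl tartrate (12 mol%), t-BuOOH (2 equiv, anhydrous), 4 Å MS, CH2Cl2, −20 °C
Reagents that add atoms: tert-butyl hydroperoxide, CC(C)(C)OO
Why: Katsuki–Sharpless asymmetric epoxidation oxidises only the alkene of the allylic alcohol, and the D-(−)-tartrate catalyst gives the (2R,3R)-epoxide (the L-(+)-ester gives 2S,3S with (E)-2-methylalk-2-en-1-ols), which sets both stereocentres of the later diol.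

Step 3
Reactants: 3 (2R,3R,6E)-2,3-epoxy-2,6-dimethyl-10-methylidenedodeca-6,11-dien-1-ol; 4 prenylmagnesium chloride [(3-methylbut-2-en-1-yl)magnesium chloride]
Product: 6 (6E,10R,11R)-10,11-epoxy-7,11,15-trimethyl-3-methylidenehexadeca-1,6,14-triene, via epoxy triflate 5 (not isolated)
Conditions: Tf2O (1.1 equiv), 2,6-lutidine (1.3 equiv), CH2Cl2, −78 °C; cold filtration through a short silica pad, solution used at once; then 4 (2 equiv), CuI (10 mol%), THF, −78 → −30 °C
Reagents that add atoms: none
Why: Copper-catalysed Grignard coupling with a primary alkyl triflate (Kochi-type sp3–sp3 coupling) displaces the triflate at −78 °C while the trisubstituted epoxide is inert, and the prenyl–copper species bonds through its unhindered CH2 terminus, so neither stereocentre is touched.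

Step 4
Reactants: 6 (6E,10R,11R)-10,11-epoxy-7,11,15-trimethyl-3-methylidenehexadeca-1,6,14-triene
Product: 7 (6E,10R,11S)-7,11,15-trimethyl-3-methylidenehexadeca-1,6,14-triene-10,11-diol
Conditions: HClO4 (0.2 M aq., 10 mol%), THF/H2O 3:1, 0 °C, 1 h
Reagents that add atoms: water, O
Why: Acid-catalysed epoxide hydration in which water attacks the tertiary carbon C11 anti to the breaking C–O bond (borderline SN2), so C11 is inverted to S while C10 stays R, giving the anti (10R,11S)-diol.

Step 5
Reactants: 7 (6E,10R,11S)-7,11,15-trimethyl-3-methylidenehexadeca-1,6,14-triene-10,11-diol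
Product: 8 (6E,10R,11S)-11-hydroxy-7,11,15-trimethyl-3-methylidenehexadeca-1,6,14-trien-10-yl acetate
Conditions: Ac2O (1.5 equiv), pyridine (3 equiv), DMAP (5 mol%), CH2Cl2, 0 °C → rt
Reagents that add atoms: acetic anhydride, CC(=O)OC(C)=O
Why: DMAP-catalysed acylation takes the secondary hydroxyl only, the tertiary one being too hindered under these conditions, and no stereocentre is touched.

Step 6
Reactants: 8 (6E,10R,11S)-11-hydroxy-7,11,15-trimethyl-3-methylidenehexadeca-1,6,14-trien-10-yl acetate; 9 toluquinone (2-methyl-1,4-benzoquinone)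
Product: 14 chabrolonaphthoquinone B, via Diels–Alder adduct 10 (not isolated), via dihydronaphthalenediol 11 (not isolated), via dihydronaphthoquinone 12 (not isolated), via naphthalenediol 13 (not isolated)
Conditions: 9 (1.1 equiv), BF3·OEt2 (1.5 equiv), CH2Cl2, −40 → −20 °C, 1 h; Et3N (5 equiv), −40 °C → rt; activated MnO2 (10 equiv), rt, 3 h
Reagents that add atoms: none
Why: Lewis-acid-directed quinone Diels–Alder reaction followed by enolisation and oxidative aromatisation: BF3 binds the more basic C4 carbonyl of 9 (vinylogous donation from the methyl group), so C6 becomes the electrophilic terminus and the diene CH2 next to the substituted carbon bonds there ("para" orientation, chain at C7 of the 2-methylnaphthoquinone), after which Et3N enolises 10 and MnO2 removes four hydrogens through 11–13; the ring-fusion centres are transient and the side-chain centres are not involved.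

**Compound list**
1 | (E)-β-farnesene, (6E)-7,11-dimethyl-3-methylidenedodeca-1,6,10-triene | C=CC(=C)CC/C=C(C)/CCC=C(C)C | starting material
2 | (2E,6E)-2,6-dimethyl-10-methylidenedodeca-2,6,11-trien-1-ol | C=CC(=C)CC/C=C(C)/CC/C=C(C)/CO | intermediate
3 | (2R,3R,6E)-2,3-epoxy-2,6-dimethyl-10-methylidenedodeca-6,11-dien-1-ol | OC[C@@]1(C)O[C@@H]1CC/C(C)=C/CCC(=C)C=C | intermediate
4 | prenylmagnesium chloride, (3-methylbut-2-en-1-yl)magnesium chloride | CC(C)=CC[Mg]Cl | starting material
5 | (2R,3R,6E)-2,3-epoxy-2,6-dimethyl-10-methylidenedodeca-6,11-dien-1-yl trifluoromethanesulfonate | O=S(=O)(OC[C@@]1(C)O[C@@H]1CC/C(C)=C/CCC(=C)C=C)C(F)(F)F | intermediate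
6 | (6E,10R,11R)-10,11-epoxy-7,11,15-trimethyl-3-methylidenehexadeca-1,6,14-triene | CC(C)=CCC[C@@]1(C)O[C@@H]1CC/C(C)=C/CCC(=C)C=C | intermediate
7 | (6E,10R,11S)-7,11,15-trimethyl-3-methylidenehexadeca-1,6,14-triene-10,11-diol | O[C@H](CC/C(C)=C/CCC(=C)C=C)[C@@](C)(O)CCC=C(C)C | intermediate
8 | (6E,10R,11S)-11-hydroxy-7,11,15-trimethyl-3-methylidenehexadeca-1,6,14-trien-10-yl acetate | CC(=O)O[C@H](CC/C(C)=C/CCC(=C)C=C)[C@@](C)(O)CCC=C(C)C | intermediate
9 | toluquinone, 2-methyl-1,4-benzoquinone | CC1=CC(=O)C=CC1=O | starting material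
10 | (3E,7R,8S)-8-hydroxy-4,8,12-trimethyl-1-(cis-7-methyl-5,8-dioxo-1,4,4a,5,8,8a-hexahydronaphthalen-2-yl)trideca-3,11-dien-7-yl acetate (both cis ring-fusion diastereomers form; one drawn) | CC(=O)O[C@H](CC/C(C)=C/CCC1=CC[C@@H]2[C@H](C1)C(=O)C(C)=CC2=O)[C@@](C)(O)CCC=C(C)C | intermediate
11 | (3E,7R,8S)-1-(5,8-dihydroxy-7-methyl-1,4-dihydronaphthalen-2-yl)-8-hydroxy-4,8,12-trimethyltrideca-3,11-dien-7-yl acetate | CC(=O)O[C@H](CC/C(C)=C/CCC1=CCc2c(C1)c(O)c(C)cc2O)[C@@](C)(O)CCC=C(C)C | intermediate
12 | (3E,7R,8S)-8-hydroxy-4,8,12-trimethyl-1-(7-methyl-5,8-dioxo-1,4,5,8-tetrahydronaphthalen-2-yl)trideca-3,11-dien-7-yl acetate | CC(=O)O[C@H](CC/C(C)=C/CCC1=CCC2=C(C1)C(=O)C(C)=CC2=O)[C@@](C)(O)CCC=C(C)C | intermediate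
13 | (3E,7R,8S)-1-(5,8-dihydroxy-7-methylnaphthalen-2-yl)-8-hydroxy-4,8,12-trimethyltrideca-3,11-dien-7-yl acetate | CC(=O)O[C@H](CC/C(C)=C/CCc1ccc2c(O)cc(C)c(O)c2c1)[C@@](C)(O)CCC=C(C)C | intermediate
14 | chabrolonaphthoquinone B, (3E,7R,8S)-8-hydroxy-4,8,12-trimethyl-1-(7-methyl-5,8-dioxo-5,8-dihydronaphthalen-2-yl)trideca-3,11-dien-7-yl acetate | CC(=O)O[C@H](CC/C(C)=C/CCc1ccc2c(c1)C(=O)C(C)=CC2=O)[C@@](C)(O)CCC=C(C)C | target

**Step count and risks**
Total step count: 6. Longest linear sequence: 6 (1 → 2 → 3 → 6 → 7 → 8 → 14); 4 and 9 are bought.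

The three steps most likely to fail are steps 3, 4 and 6.

Step 3 may give the branched (γ) prenyl isomer, or the displacement next to the fully substituted epoxide carbon may be slow. In the fallback the C5 unit is brought in as a sulfone-stabilised carbanion, which can bond only through its α-carbon. It sets out from 5, which is alkylated at −78 °C with lithiated 3-methylbut-2-enyl phenyl sulfone (n-BuLi, THF) to give the epoxy sulfone (6E,10R,11R)-10,11-epoxy-7,11,15-trimethyl-3-methylidene-13-(phenylsulfonyl)hexadeca-1,6,14-triene F1 as a mixture of C13 epimers. Buffered reductive desulfonylation (Na(Hg), Na2HPO4, MeOH/THF, −20 °C) removes the sulfonyl group, and the route is rejoined at 6.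

Step 4 may leak: attack at C10 gives the enantiomeric anti diol, and partial retention at C11 or cation–alkene cyclisation are also possible. In the fallback the inversion is moved to the secondary carbon and made a titanium-directed SN2 event. It sets out from 2, which is epoxidised with the enantiomeric catalyst (Ti(OiPr)4, L-(+)-diethyl tartrate, t-BuOOH) to the (2S,3S)-epoxy alcohol F2. Ti(OiPr)4-mediated opening with benzoic acid (Caron–Sharpless) attacks C3 with inversion and gives the diol benzoate F3. Tosylation of the primary hydroxyl (TsCl, Et3N, cat. Bu2SnO) gives the tosylate F4. K2CO3 in MeOH removes the benzoate and closes the tertiary alkoxide onto C1 to give the hydroxy epoxide F5. Its unhindered CH2 terminus is opened by 4 (3 equiv) with CuI (10 mol%) at −40 °C, which gives diol 7 directly with both centres correct; the route is rejoined at 7.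

Step 6 may give a mixture of 2,6- and 2,7-regioisomers, or BF3 may ionise the tertiary alcohol. In the fallback the regiocontrol is moved into the dienophile and no Lewis acid is used. It sets out from 8, which is heated with 2-bromo-5-methyl-1,4-benzoquinone (CC1=CC(=O)C(Br)=CC1=O; toluene, 60 °C). The bromine steers the diene CH2 terminus to the unsubstituted carbon of the bromo-alkene and gives the cis 4a-bromo adduct F6. Et3N eliminates HBr across C4a–C8a, and the route is rejoined at 12, which is carried on to 13 and 14 with Et3N and MnO2 as in step 6.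

**Further compounds**
F1 | step 3 | (6E,10R,11R)-10,11-epoxy-7,11,15-trimethyl-3-methylidene-13-(phenylsulfonyl)hexadeca-1,6,14-triene (C13 epimers) | CC(C)=CC(C[C@@]1(C)O[C@@H]1CC/C(C)=C/CCC(=C)C=C)S(=O)(=O)c1ccccc1
F2 | step 4 | (2S,3S,6E)-2,3-epoxy-2,6-dimethyl-10-methylidenedodeca-6,11-dien-1-ol | OC[C@]1(C)O[C@H]1CC/C(C)=C/CCC(=C)C=C
F3 | step 4 | (2S,3R,6E)-1,2-dihydroxy-2,6-dimethyl-10-methylidenedodeca-6,11-dien-3-yl benzoate | O=C(O[C@H](CC/C(C)=C/CCC(=C)C=C)[C@@](C)(O)CO)c1ccccc1
F4 | step 4 | (2S,3R,6E)-2-hydroxy-2,6-dimethyl-10-methylidene-1-(tosyloxy)dodeca-6,11-dien-3-yl benzoate | O=C(O[C@H](CC/C(C)=C/CCC(=C)C=C)[C@@](C)(O)COS(=O)(=O)c1ccc(C)cc1)c1ccccc1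
F5 | step 4 | (1R,4E)-4-methyl-8-methylidene-1-[(2S)-2-methyloxiran-2-yl]deca-4,9-dien-1-ol | O[C@H](CC/C(C)=C/CCC(=C)C=C)[C@@]1(C)OC1
F6 | step 6 | (3E,7R,8S)-1-(cis-4a-bromo-7-methyl-5,8-dioxo-1,4,4a,5,8,8a-hexahydronaphthalen-2-yl)-8-hydroxy-4,8,12-trimethyltrideca-3,11-dien-7-yl acetate (one of two cis diastereomers drawn) | CC(=O)O[C@H](CC/C(C)=C/CCC1=CC[C@]2(Br)[C@H](C1)C(=O)C(C)=CC2=O)[C@@](C)(O)CCC=C(C)C
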